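Everything rests on cutting the C2–C3 bond of flavanone ring C. In the ring-opened form C2 is a methylene flanked by O1 and by ring B, whose para oxygen O4' feeds electron density into it. Its two enantiotopic C–H bonds are therefore the best hydride donors present and sit within six-membered reach of a carbene centred on C3. One chiral dirhodium-catalysed C–H insertion thus forms C2–C3, closes ring C and sets (2S) under neutral conditions. The precursor is a ring A diazomethyl ketone carrying the finished ring B–apigenin biaryl as an arylmethyl ether on O1, a triisopropylsilyl group on O5 and benzyl ethers on the other five phenols.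

Key step: step 12

Remark on locants: the flavanone half is numbered O1, C2–C8a (rings A and C) and C1'–C6' (ring B); the flavone half carries doubly primed (chromenone) and triply primed (its 4-oxyphenyl ring) locants; steps 1–3 use plain apigenin numbering.
Remark on the axis: the C3'–C6'' bond has three ortho oxygens (O4', O5'', O7'') and one ortho hydrogen; since the target is drawn without an axial descriptor, rotation is assumed fast enough that no separable atropisomers arise.
Remark on the sense of induction: which C2 hydrogen a given enantiomer of Rh2(PTTL)4 selects in this substrate type is not established; the enantiomer that gives (2S)-16 is meant. A trial on the simple 4-benzyloxybenzyl ether lacking the flavone unit shows which one this is, either being available from the corresponding tert-leucine.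
Remark on O5: its protecting group must offer no C–H within reach of C3. It must also have no acyl character, because an ester or carbonate there would undergo Baker–Venkataraman-type acyl transfer to the enolate during diazo transfer. A bulky silyl ether meets both demands.

Step 1
Reactants: 1 apigenin
Product: 2 7,4'-di-O-benzylapigenin (5-OH free)
Conditions: BnBr (2.1 equiv), K2CO3, DMF, rt
Reagents that add atoms: benzyl bromide, BrCc1ccccc1
Why: Williamson etherification; the 7- and 4'-phenols are free and acidic, whereas the 5-OH is held in a hydrogen bond to the C4 carbonyl and should stay unreacted with two equivalents of bromide at room temperature.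

Step 2
Reactants: 2 7,4'-di-O-benzylapigenin
Product: 3 7,4'-di-O-benzyl-6-iodoapigenin
Conditions: BnMe3N·ICl2 (1.1 equiv), CaCO3, CH2Cl2/MeOH, rt
Reagents that add atoms: benzyltrimethylammonium dichloroiodate, C[N+](C)(C)Cc1ccccc1.Cl[I-]Cl
Why: Electrophilic aromatic iodination; with the 5-OH free and O7 alkylated, this buffered dichloroiodate system is known to iodinate 5,7-dioxygenated flavones at C6, ortho to the free phenol, in preference to C8 and to the much less activated 4-benzyloxyphenyl ring.

Step 3
Reactants: 3 7,4'-di-O-benzyl-6-iodoapigenin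
Product: 4 5,7,4'-tri-O-benzyl-6-iodoapigenin
Conditions: BnBr (1.5 equiv), K2CO3, DMF, 70 °C
Reagents that add atoms: benzyl bromide, BrCc1ccccc1
Why: Williamson etherification under forcing conditions; heating in DMF breaks the chelate of the 5-OH, the only nucleophile left, and the aryl iodide is inert to carbonate.

Step 4
Reactants: 5 3-bromo-4-hydroxybenzaldehyde
Product: 6 4-(benzyloxy)-3-bromobenzaldehyde
Conditions: BnBr (1.1 equiv), K2CO3, DMF, rt
Reagents that add atoms: benzyl bromide, BrCc1ccccc1
Why: Williamson etherification of the single, acidic phenol para to the formyl group; aldehyde and aryl bromide do not react with carbonate.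

Step 5
Reactants: 6 4-(benzyloxy)-3-bromobenzaldehyde
Product: 7 [4-(benzyloxy)-3-bromophenyl]methanol
Conditions: NaBH4, MeOH/THF, 0 °C
Reagents that add atoms: none
Why: Borohydride reduction of the aldehyde, placed on the small fragment so that no hydride reagent ever meets the flavone enone.

Step 6
Reactants: 7 [4-(benzyloxy)-3-bromophenyl]methanol
Product: 8 [4-(benzyloxy)-3-(4,4,5,5-tetramethyl-1,3,2-dioxaborolan-2-yl)phenyl]methanol
Conditions: B2pin2 (1.2 equiv), Pd(dppf)Cl2 (3 mol %), KOAc, 1,4-dioxane, 90 °C
Reagents that add atoms: bis(pinacolato)diboron, CC1(C)OB(OC1(C)C)B1OC(C)(C)C(C)(C)O1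
Why: Miyaura borylation (oxidative addition of the aryl bromide to zerovalent palladium, acetate-assisted transmetalation from the diboron reagent), which tolerates free benzylic alcohols and benzyl ethers.

Step 7
Reactants: 4 5,7,4'-tri-O-benzyl-6-iodoapigenin; 8 [4-(benzyloxy)-3-(pinacolatoboryl)phenyl]methanol
Product: 9 biaryl alcohol, 5,7-bis(benzyloxy)-2-[4-(benzyloxy)phenyl]-6-[2-(benzyloxy)-5-(hydroxymethyl)phenyl]-4H-chromen-4-one
Conditions: Pd(OAc)2 (5 mol %), SPhos (10 mol %), K3PO4, toluene/H2O 10:1, 90 °C
Reagents that add atoms: none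
Why: Suzuki–Miyaura coupling; the doubly ortho-flanked partner is placed on the halide side as the reactive iodide, and a bulky electron-rich biarylphosphine is the established answer for biaryls with three ortho substituents, flavone C6–aryl bonds lying within the known scope.

Step 8
Reactants: 10 2,4,6-trihydroxyacetophenone
Product: 11 1-[4-(benzyloxy)-2,6-dihydroxyphenyl]ethanone
Conditions: BnBr (1.0 equiv), K2CO3 (1.0 equiv), acetone, reflux
Reagents that add atoms: benzyl bromide, BrCc1ccccc1
Why: Williamson etherification with one equivalent of bromide; the 4-OH is the most acidic hydroxyl and the only one not hydrogen-bonded to the acetyl group, so it should react first, and any dibenzyl ether is removed by chromatography at this cheap stage.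

Step 9
Reactants: 11 1-[4-(benzyloxy)-2,6-dihydroxyphenyl]ethanone
Product: 12 1-[4-(benzyloxy)-2-hydroxy-6-(triisopropylsilyloxy)phenyl]ethanone
Conditions: i-Pr3SiCl (1.1 equiv), imidazole, DMF, 0 °C to rt
Reagents that add atoms: chlorotriisopropylsilane, CC(C)[Si](Cl)(C(C)C)C(C)C
Why: Phenol silylation; the two hydroxyls are equivalent, and once one has reacted the other is locked in the chelate with the carbonyl, so the bulky chlorosilane should stop at the monoether.

Step 10
Reactants: 9 biaryl alcohol; 12 1-[4-(benzyloxy)-2-hydroxy-6-(triisopropylsilyloxy)phenyl]ethanone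
Product: 13 methyl ketone, 1-{4-(benzyloxy)-2-[(4-benzyloxy-3-(5,7,4'-tri-O-benzylapigenin-6-yl)phenyl)methoxy]-6-(triisopropylsilyloxy)phenyl}ethanone
Conditions: PPh3, DIAD, THF, 0 °C to rt
Reagents that add atoms: none
Why: Mitsunobu etherification of an acidic ortho-acylphenol with a primary, para-alkoxy-activated benzylic alcohol; the neutral medium spares the base-labile aryl silyl ether and makes isolation of an unstable para-alkoxybenzyl bromide unnecessary.

Step 11
Reactants: 13 methyl ketone
Product: 15 diazoketone, 2-diazo-1-{4-(benzyloxy)-2-[(4-benzyloxy-3-(5,7,4'-tri-O-benzylapigenin-6-yl)phenyl)methoxy]-6-(triisopropylsilyloxy)phenyl}ethanone, via trifluoroacetyl diketone 14 (not isolated)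
Conditions: LiN(SiMe3)2 (1.1 equiv), THF, −78 °C; CF3CO2CH2CF3, −78 °C; cold 0.5 M HCl wash; then p-ABSA, Et3N, H2O (1 equiv), MeCN/THF, rt
Reagents that add atoms: 2,2,2-trifluoroethyl trifluoroacetate, O=C(OCC(F)(F)F)C(F)(F)F (its CF3CO group is carried only as far as 14); 4-acetamidobenzenesulfonyl azide, CC(=O)Nc1ccc(cc1)S(=O)(=O)N=[N+]=[N-]
Why: Detrifluoroacetylative diazo transfer (Regitz type); the kinetic lithium enolate of the only enolisable ketone is trifluoroacetylated, the activated diketone 14 takes the diazo group from the sulfonyl azide and sheds the trifluoroacetyl group as the N-sulfonylamide, and holding the enolate at −78 °C is meant to prevent migration of silicon from the aryl oxygen to the enolate oxygen.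

Step 12
Reactants: 15 diazoketone
Product: 16 (2S)-5-O-triisopropylsilyl-7,4',5'',7'',4'''-penta-O-benzyl ether of the target
Conditions: Rh2(PTTL)4 [dirhodium tetrakis(N-phthaloyl-tert-leucinate)] (2 mol %, enantiomer as required for (2S)-16), 4 Å MS, CH2Cl2, 0 °C, 15 added by syringe pump (final 0.005 M)
Reagents that add atoms: none
Why: Rh2(PTTL)4 binds the diazo carbon of 15, N2 departs, and the electrophilic rhodium carbene at C3 draws hydride character from one C2–H bond while the C2–C3 bond forms in a concerted, asynchronous three-centre transition state that releases the catalyst. The closest known reaction type is the chiral dirhodium carboxylate-catalysed intramolecular C–H insertion of ortho-alkoxyaryl diazoketones to chroman-4-ones, and the same phthaloyl-tert-leucinate catalyst is known to tell apart the enantiotopic hydrogens of aryl arylmethyl ethers in the related closure of 2-aryl-2,3-dihydrobenzofurans; the level of selectivity for a terminal diazoketone is not secured and is the one open question of the route. Ring C closes by 1,6-insertion through a six-membered transition state (C3, C4, C4a, C8a, O1, C2), since the 1,5-position is O1 and bears no hydrogen. C2 is set by the chiral pocket of the four N-phthaloyl-tert-leucinate ligands, which exposes only one of the two C2 hydrogens to the carbene, and the neutral, non-enolising medium gives the new centre no way to racemise through the chalcone. Site selectivity is secured by the substrate, because O5 carries silicon and O1–CH2 is then the only activated C–H within reach: the O7 benzyl group lies meta to the ketone on the far edge of ring A, the other four O–CH2Ph groups could be reached only through rings of twelve or more members, and slow addition at high dilution holds back intermolecular insertion and carbene dimerisation. Chemoselectivity against attack of an ether oxygen on the carbene (oxonium ylide, then Stevens 1,2-shift) is helped by the low basicity of O1, a vinylogous ester oxygen, by the bulk of the silyl group around O5, by O4', which raises the hydride-donor power of C2–H, and by a bulky rhodium carboxylate in place of copper, which favours ylides.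

Step 13
Reactants: 16 (2S)-5-O-silyl penta-O-benzyl flavanone
Product: 17 (2S)-7,4',5'',7'',4'''-penta-O-benzyl ether of the target (5-OH free)
Conditions: Bu4NF (1.1 equiv), AcOH (1.2 equiv), THF, 0 °C
Reagents that add atoms: none
Why: Fluoride-mediated desilylation; an aryl silyl ether ortho to a carbonyl is cleaved quickly, and acetic acid protonates the phenoxide and tempers the basicity of fluoride so that ring C should not open to the chalcone and (2S) is kept.

Step 14
Reactants: 17 (2S)-penta-O-benzyl flavanone
Product: 18 target, (2S)-2,3-dihydrorobustaflavone [(2S)-naringenin joined through C3' to C6'' of apigenin]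
Conditions: H2 (1 atm), 10% Pd/C, THF/MeOH 1:1, rt
Reagents that add atoms: none
Why: Catalytic hydrogenolysis of five primary aryl benzyl ethers under neutral conditions; these O–CH2Ph bonds are cleaved far faster than the secondary, ring-bound C2–O1 bond, the flavone C2''=C3'' bond and both chelated carbonyls are slow to reduce at 1 atm, and C2 is not touched.

Compound list
1 | apigenin | O=c1cc(-c2ccc(O)cc2)oc2cc(O)cc(O)c12 | starting material
2 | 7,4'-di-O-benzylapigenin | O=c1cc(-c2ccc(OCc3ccccc3)cc2)oc2cc(OCc3ccccc3)cc(O)c12 | intermediate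
3 | 7,4'-di-O-benzyl-6-iodoapigenin | O=c1cc(-c2ccc(OCc3ccccc3)cc2)oc2cc(OCc3ccccc3)c(I)c(O)c12 | intermediate
4 | 5,7,4'-tri-O-benzyl-6-iodoapigenin | O=c1cc(-c2ccc(OCc3ccccc3)cc2)oc2cc(OCc3ccccc3)c(I)c(OCc3ccccc3)c12 | intermediate
5 | 3-bromo-4-hydroxybenzaldehyde | O=Cc1ccc(O)c(Br)c1 | starting material
6 | 4-(benzyloxy)-3-bromobenzaldehyde | O=Cc1ccc(OCc2ccccc2)c(Br)c1 | intermediate
7 | [4-(benzyloxy)-3-bromophenyl]methanol | OCc1ccc(OCc2ccccc2)c(Br)c1 | intermediate
8 | [4-(benzyloxy)-3-(4,4,5,5-tetramethyl-1,3,2-dioxaborolan-2-yl)phenyl]methanol | OCc1ccc(OCc2ccccc2)c(B2OC(C)(C)C(C)(C)O2)c1 | intermediate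
9 | 5,7-bis(benzyloxy)-2-[4-(benzyloxy)phenyl]-6-[2-(benzyloxy)-5-(hydroxymethyl)phenyl]-4H-chromen-4-one | OCc1ccc(OCc2ccccc2)c(-c2c(OCc3ccccc3)cc3oc(-c4ccc(OCc5ccccc5)cc4)cc(=O)c3c2OCc2ccccc2)c1 | intermediate
10 | 2,4,6-trihydroxyacetophenone | CC(=O)c1c(O)cc(O)cc1O | starting material
11 | 1-[4-(benzyloxy)-2,6-dihydroxyphenyl]ethanone | CC(=O)c1c(O)cc(OCc2ccccc2)cc1O | intermediate
12 | 1-[4-(benzyloxy)-2-hydroxy-6-(triisopropylsilyloxy)phenyl]ethanone | CC(=O)c1c(O)cc(OCc2ccccc2)cc1O[Si](C(C)C)(C(C)C)C(C)C | intermediate
13 | 1-{4-(benzyloxy)-2-[(4-benzyloxy-3-(5,7,4'-tri-O-benzylapigenin-6-yl)phenyl)methoxy]-6-(triisopropylsilyloxy)phenyl}ethanone | CC(=O)c1c(OCc2ccc(OCc3ccccc3)c(-c3c(OCc4ccccc4)cc4oc(-c5ccc(OCc6ccccc6)cc5)cc(=O)c4c3OCc3ccccc3)c2)cc(OCc2ccccc2)cc1O[Si](C(C)C)(C(C)C)C(C)C | intermediate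
14 | 4,4,4-trifluoro-1-aryl-butane-1,3-dione derived from 13 (aryl as in 13; not isolated) | FC(F)(F)C(=O)CC(=O)c1c(OCc2ccc(OCc3ccccc3)c(-c3c(OCc4ccccc4)cc4oc(-c5ccc(OCc6ccccc6)cc5)cc(=O)c4c3OCc3ccccc3)c2)cc(OCc2ccccc2)cc1O[Si](C(C)C)(C(C)C)C(C)C | intermediate
15 | 2-diazo-1-{4-(benzyloxy)-2-[(4-benzyloxy-3-(5,7,4'-tri-O-benzylapigenin-6-yl)phenyl)methoxy]-6-(triisopropylsilyloxy)phenyl}ethanone | [N-]=[N+]=CC(=O)c1c(OCc2ccc(OCc3ccccc3)c(-c3c(OCc4ccccc4)cc4oc(-c5ccc(OCc6ccccc6)cc5)cc(=O)c4c3OCc3ccccc3)c2)cc(OCc2ccccc2)cc1O[Si](C(C)C)(C(C)C)C(C)C | intermediate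
16 | (2S)-5-O-triisopropylsilyl-7,4',5'',7'',4'''-penta-O-benzyl-2,3-dihydrorobustaflavone | O=C1C[C@@H](c2ccc(OCc3ccccc3)c(-c3c(OCc4ccccc4)cc4oc(-c5ccc(OCc6ccccc6)cc5)cc(=O)c4c3OCc3ccccc3)c2)Oc2cc(OCc3ccccc3)cc(O[Si](C(C)C)(C(C)C)C(C)C)c21 | intermediate
17 | (2S)-7,4',5'',7'',4'''-penta-O-benzyl-2,3-dihydrorobustaflavone | O=C1C[C@@H](c2ccc(OCc3ccccc3)c(-c3c(OCc4ccccc4)cc4oc(-c5ccc(OCc6ccccc6)cc5)cc(=O)c4c3OCc3ccccc3)c2)Oc2cc(OCc3ccccc3)cc(O)c21 | intermediate
18 | (2S)-2,3-dihydrorobustaflavone (CNP0277421.1) | O=C1C[C@@H](c2ccc(O)c(-c3c(O)cc4oc(-c5ccc(O)cc5)cc(=O)c4c3O)c2)Oc2cc(O)cc(O)c21 | target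

Total step count: 14.
Longest linear sequence: 9 steps (1 → 2 → 3 → 4 → 9 → 13 → 15 → 16 → 17 → 18; the chain from 5 through 6, 7, 8 and 9 is equally long).

Steps most likely to fail

1. Step 12. Three processes may intervene. An ether oxygen may attack the carbene, followed by 1,2-migration of the arylmethyl group. The carbene may dimerise. The catalyst pocket may discriminate too weakly between the two enantiotopic C2 hydrogens, the large flavone substituent at C3' sitting close to it. The fallback uses no carbene and only known chemistry.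
   - It sets out from 9 and 11. Alcohol 9 is oxidised with MnO2 in CH2Cl2 to the biaryl aldehyde F1.
   - The aldehyde and dihydroxyacetophenone 11 are condensed with pyrrolidine in EtOH at 60 °C (Claisen–Schmidt condensation through the enamine).
   - The resulting (E)-2',6'-dihydroxychalcone F2 closes in the same flask by oxa-Michael addition to the racemic 5-hydroxyflavanone F3.
   - The racemate is separated on a polysaccharide-based chiral stationary phase into 17 and the (2R)-enantiomer F4.
   - The unwanted enantiomer is re-equilibrated to the racemate with the same amine through ring opening to the chalcone and recycled.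
   - The route is rejoined at 17, and steps 9 to 13 drop out.

2. Step 7. Transmetalation at the palladium centre on the doubly ortho-flanked C6'' may be slow. Protodeboronation of the electron-rich boronate and reductive deiodination could then take over. The fallback is a base-free Stille coupling.
   - It sets out from 7, which is stannylated with (Bu3Sn)2 and Pd(PPh3)4 in toluene at 110 °C to [4-(benzyloxy)-3-(tributylstannyl)phenyl]methanol F5.
   - This stannane is coupled with iodide 4 under Pd(PPh3)4, CuI and CsF in DMF at 60 °C.
   - The copper/fluoride pair speeds up transfer of hindered aryl groups, and no boron species is present to be lost.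
   - The route is rejoined at 9.

3. Step 14. Over-reduction may occur, by hydrogenolytic opening of ring C at the benzylic C2–O1 bond or by saturation of the flavone C2''–C3'' bond. The reaction may also stall when partly deprotected material precipitates on the catalyst. The fallback is a non-reductive debenzylation.
   - It sets out from 17 and uses BCl3 with pentamethylbenzene as benzyl cation scavenger in CH2Cl2 at −78 °C, followed by a methanol quench.
   - This removes aryl benzyl ethers without touching alkenes, carbonyls or the C2–O1 bond.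
   - It arrives directly at 18 and makes no new compound (F0).

Further compounds
F1 | step 12 | 4-(benzyloxy)-3-[5,7-bis(benzyloxy)-2-(4-benzyloxyphenyl)-4-oxo-4H-chromen-6-yl]benzaldehyde | O=Cc1ccc(OCc2ccccc2)c(-c2c(OCc3ccccc3)cc3oc(-c4ccc(OCc5ccccc5)cc4)cc(=O)c3c2OCc2ccccc2)c1
F2 | step 12 | (E)-2',6'-dihydroxy-4'-benzyloxychalcone bearing 4-OBn and 3-(5,7,4'-tri-O-benzylapigenin-6-yl) on its styryl ring | O=C(/C=C/c1ccc(OCc2ccccc2)c(-c2c(OCc3ccccc3)cc3oc(-c4ccc(OCc5ccccc5)cc4)cc(=O)c3c2OCc2ccccc2)c1)c1c(O)cc(OCc2ccccc2)cc1O
F3 | step 12 | racemic 7,4',5'',7'',4'''-penta-O-benzyl-2,3-dihydrorobustaflavone | O=C1CC(c2ccc(OCc3ccccc3)c(-c3c(OCc4ccccc4)cc4oc(-c5ccc(OCc6ccccc6)cc5)cc(=O)c4c3OCc3ccccc3)c2)Oc2cc(OCc3ccccc3)cc(O)c21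
F4 | step 12 | (2R)-7,4',5'',7'',4'''-penta-O-benzyl-2,3-dihydrorobustaflavone | O=C1C[C@H](c2ccc(OCc3ccccc3)c(-c3c(OCc4ccccc4)cc4oc(-c5ccc(OCc6ccccc6)cc5)cc(=O)c4c3OCc3ccccc3)c2)Oc2cc(OCc3ccccc3)cc(O)c21
F5 | step 7 | [4-(benzyloxy)-3-(tributylstannyl)phenyl]methanol | OCc1ccc(OCc2ccccc2)c([Sn](CCCC)(CCCC)CCCC)c1
F0 | step 14 | none | none
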